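## Retrosynthetic overview

1. Target ⇒ phenol desilylation, late epoxidation of C3=C4 on the trans-fused bicycle, and acylation of the C8 hydroxyl with a silyl-protected isovanillic acid chloride (fragment C).
2. 8β,10α-Diol ⇒ 10α-hydroxy-8-ketone (hydroxyl-directed reduction) ⇒ 9α,10α-epoxy-8-ketone (SmI2 opening) ⇒ 8α-allylic alcohol (hydroxyl-directed epoxidation); the temporary 8α-hydroxyl sets C10 and is then inverted through the ketone.
3. Seven-membered ring ⇒ ring-closing metathesis forming C9=C10 between a C8 vinyl carbinol and the C1 isopropenyl group.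
4. Metathesis diene ⇒ copper-mediated anti-SN2′ coupling (C5–C6) of a cyclopentenyl picolinate (fragment A, from (R)-4-silyloxycyclopentenone) with the Grignard reagent of fragment B (Evans syn-aldol of an isovaleryl imide with acrolein).
5. Ring order: the five-membered carbocycle is bought in and carried through, the seven-membered ring is closed by metathesis, the oxirane is formed last.

Convention: bicyclic compounds use guaiane numbering (C1 and C5 ring fusion; C2–C4 complete the five-membered ring, methyl on C4; C6–C10 complete the seven-membered ring, isopropyl on C7, methyl on C10); α = below, β = above the plane in the usual drawing. The target is (1R,3R,4S,5S,7R,8R,10R).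

Assumption: (R)-4-[(tert-butyldimethylsilyl)oxy]cyclopent-2-en-1-one, (R)-4-benzyloxazolidin-2-one and isovanillin are taken as inexpensive catalogue chemicals.

## Fragment A

Step 1
Reactants: 1 (R)-4-[(tert-butyldimethylsilyl)oxy]cyclopent-2-en-1-one
Product: 4 (R)-4-(prop-1-en-2-yl)cyclopent-2-en-1-one, via silyl enol ether 2 (not isolated), via silyloxy ketone 3 (not isolated)
Conditions: isopropenylMgBr (1.5 equiv), CuBr·SMe2 (10 mol %), Me3SiCl, THF, −78 °C; 1 M HCl work-up; then DBU (1.1 equiv), CH2Cl2, 0 °C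
Reagents that add atoms: isopropenylmagnesium bromide, C=C(C)[Mg]Br
Why: Copper-catalysed 1,4-addition of the alkenyl Grignard reagent occurs anti to the silyloxy group, and E1cB loss of silanol after hydrolysis transposes the enone, so the new stereocentre (the future C1, H α) is set by the single stereocentre of 1.

Step 2
Reactants: 4 (R)-4-(prop-1-en-2-yl)cyclopent-2-en-1-one
Product: 5 (R)-2-iodo-4-(prop-1-en-2-yl)cyclopent-2-en-1-one
Conditions: I2 (1.5 equiv), pyridine/CH2Cl2 (1:1), 0 °C → rt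
Reagents that add atoms: iodine, II
Why: α-Iodination of the enone by the pyridine addition–iodination–elimination sequence (Baylis–Hillman-type) leaves the stereocentre and the isopropenyl group untouched.

Step 3
Reactants: 5 (R)-2-iodo-4-(prop-1-en-2-yl)cyclopent-2-en-1-one
Product: 6 (R)-2-methyl-4-(prop-1-en-2-yl)cyclopent-2-en-1-one
Conditions: MeZnCl (1.5 equiv), Pd(PPh3)4 (5 mol %), THF, rt
Reagents that add atoms: methylzinc chloride, C[Zn]Cl
Why: Negishi cross-coupling of the vinyl iodide installs the C4 methyl under neutral conditions that do not epimerise the γ-stereocentre.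

Step 4
Reactants: 6 (R)-2-methyl-4-(prop-1-en-2-yl)cyclopent-2-en-1-one
Product: 7 (1S,4R)-2-methyl-4-(prop-1-en-2-yl)cyclopent-2-en-1-ol
Conditions: NaBH4, CeCl3·7H2O, MeOH, −78 °C
Reagents that add atoms: none
Why: Luche 1,2-reduction delivers hydride anti to the isopropenyl group and gives the cis-1,4 alcohol, the minor trans isomer being removed by chromatography.

Step 5
Reactants: 7 (1S,4R)-2-methyl-4-(prop-1-en-2-yl)cyclopent-2-en-1-ol
Product: 8 (1S,4R)-2-methyl-4-(prop-1-en-2-yl)cyclopent-2-en-1-yl pyridine-2-carboxylate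
Conditions: picolinic acid, DCC, DMAP (cat.), CH2Cl2, rt
Reagents that add atoms: pyridine-2-carboxylic acid, OC(=O)c1ccccn1
Why: Steglich esterification with retention gives the picolinate, a chelating leaving group for copper-mediated allylic substitution.

## Fragment B

Step 6
Reactants: 9 (R)-4-benzyloxazolidin-2-one; 10 3-methylbutanoyl chloride
Product: 11 (R)-4-benzyl-3-(3-methylbutanoyl)oxazolidin-2-one
Conditions: Et3N, DMAP (cat.), CH2Cl2, 0 °C → rt
Reagents that add atoms: none
Why: N-Acylation of the oxazolidinone under nucleophilic catalysis attaches the isovaleryl unit (C6, C7 and the isopropyl group) to the chiral auxiliary.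

Step 7
Reactants: 11 (R)-4-benzyl-3-(3-methylbutanoyl)oxazolidin-2-one; 12 acrolein
Product: 15 (R)-4-benzyl-3-[(2R,3S)-3-hydroxy-2-(propan-2-yl)pent-4-enoyl]oxazolidin-2-one, via boron enolate 13 (not isolated), via boron aldolate 14 (not isolated)
Conditions: Bu2BOTf, iPr2NEt, CH2Cl2, 0 °C; 12, −78 → 0 °C; then pH 7 buffer, MeOH, 30% H2O2, 0 °C
Reagents that add atoms: none
Why: Evans boron syn-aldol reaction: the (Z)-enolate reacts through a Zimmerman–Traxler chair on the face away from the benzyl group, setting C7 (R, final) and the temporary C8 carbinol (the later 8α-hydroxyl) in a syn relationship.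

Step 8
Reactants: 15 (R)-4-benzyl-3-[(2R,3S)-3-hydroxy-2-(propan-2-yl)pent-4-enoyl]oxazolidin-2-one
Product: 16 (R)-4-benzyl-3-{(2R,3S)-2-(propan-2-yl)-3-[(triethylsilyl)oxy]pent-4-enoyl}oxazolidin-2-one
Conditions: Et3SiCl, imidazole, DMF, rt
Reagents that add atoms: chlorotriethylsilane, CC[Si](Cl)(CC)CC
Why: O-Silylation protects the secondary hydroxyl as a triethylsilyl ether that survives hydride and Grignard chemistry but falls off in dilute acid.

Step 9
Reactants: 16 (R)-4-benzyl-3-{(2R,3S)-2-(propan-2-yl)-3-[(triethylsilyl)oxy]pent-4-enoyl}oxazolidin-2-one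
Product: 17 (2S,3S)-2-(propan-2-yl)-3-[(triethylsilyl)oxy]pent-4-en-1-ol
Conditions: LiBH4, MeOH (1 equiv), THF, 0 °C
Reagents that add atoms: none
Why: Reductive cleavage of the N-acyloxazolidinone by hydride attack at the exocyclic carbonyl gives the primary alcohol (C6) and returns the auxiliary without touching the two stereocentres.

Step 10
Reactants: 17 (2S,3S)-2-(propan-2-yl)-3-[(triethylsilyl)oxy]pent-4-en-1-ol
Product: 18 (3S,4R)-4-(bromomethyl)-5-methyl-3-[(triethylsilyl)oxy]hex-1-ene
Conditions: CBr4, PPh3, imidazole, CH2Cl2, 0 °C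
Reagents that add atoms: carbon tetrabromide, BrC(Br)(Br)Br
Why: Appel bromination converts the primary alcohol into the bromide under buffered conditions that the silyl ether tolerates.

## Fragment C

Step 11
Reactants: 19 isovanillin (3-hydroxy-4-methoxybenzaldehyde)
Product: 20 3-[(tert-butyldimethylsilyl)oxy]-4-methoxybenzaldehyde
Conditions: t-BuMe2SiCl, imidazole, DMF, rt
Reagents that add atoms: tert-butylchlorodimethylsilane, CC(C)(C)[Si](C)(C)Cl
Why: Silylation masks the phenol so that it cannot be acylated later.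

Step 12
Reactants: 20 3-[(tert-butyldimethylsilyl)oxy]-4-methoxybenzaldehyde
Product: 21 3-[(tert-butyldimethylsilyl)oxy]-4-methoxybenzoic acid
Conditions: NaClO2, NaH2PO4, 2-methylbut-2-ene, t-BuOH/H2O, rt
Reagents that add atoms: sodium chlorite, [Na+].[O-]Cl=O
Why: Pinnick oxidation converts the aldehyde into the acid at about pH 4, where the aryl silyl ether is stable.

Step 13
Reactants: 21 3-[(tert-butyldimethylsilyl)oxy]-4-methoxybenzoic acid
Product: 22 3-[(tert-butyldimethylsilyl)oxy]-4-methoxybenzoyl chloride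
Conditions: (COCl)2, DMF (cat.), CH2Cl2, 0 °C → rt; used crude
Reagents that add atoms: oxalyl chloride, ClC(=O)C(Cl)=O
Why: Vilsmeier-type activation gives the acid chloride needed to acylate a hindered secondary alcohol.

## Fragment union and completion

Step 14
Reactants: 18 (3S,4R)-4-(bromomethyl)-5-methyl-3-[(triethylsilyl)oxy]hex-1-ene; 8 (1S,4R)-2-methyl-4-(prop-1-en-2-yl)cyclopent-2-en-1-yl pyridine-2-carboxylate
Product: 25 (3S,4R)-5-methyl-4-{[(1S,5R)-2-methyl-5-(prop-1-en-2-yl)cyclopent-2-en-1-yl]methyl}hex-1-en-3-ol, via Grignard reagent 23 (not isolated), via triethylsilyl ether 24 (not isolated)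
Conditions: 18 (1.6 equiv), Mg, THF, 40 °C; then CuBr·SMe2 (0.8 equiv), 8 (1.0 equiv), THF, −40 → 0 °C; then MeOH, 1 M HCl, 0 °C → rt
Reagents that add atoms: none
Why: Copper-mediated anti-SN2′ allylic substitution: the alkylcopper attacks C5 on the face opposite the picolinate, which is also the face anti to the neighbouring isopropenyl group, so C5 is set trans to C1 (H5 β) and the double bond lands at C3=C4; dilute acid then removes the silyl group.

Step 15
Reactants: 25 (3S,4R)-5-methyl-4-{[(1S,5R)-2-methyl-5-(prop-1-en-2-yl)cyclopent-2-en-1-yl]methyl}hex-1-en-3-ol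
Product: 26 1αH,5βH,7αH-guaia-3,9-dien-8α-ol
Conditions: second-generation Grubbs catalyst (5 mol %), CH2Cl2 (0.003 M), 40 °C
Reagents that add atoms: none
Why: Ring-closing metathesis between the vinyl carbinol and the isopropenyl group closes the seven-membered ring as the trisubstituted C9=C10 alkene with loss of ethene, the trisubstituted cyclopentene being too hindered and unstrained to take part.

Step 16
Reactants: 26 1αH,5βH,7αH-guaia-3,9-dien-8α-ol
Product: 27 9α,10α-epoxy-1αH,5βH,7αH-guai-3-en-8α-ol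
Conditions: VO(acac)2 (5 mol %), t-BuOOH, CH2Cl2, 0 °C → rt
Reagents that add atoms: tert-butyl hydroperoxide, CC(C)(C)OO
Why: Vanadium-catalysed hydroxyl-directed epoxidation delivers oxygen syn to the 8α-hydroxyl and only to the allylic-alcohol alkene, which fixes the C10–O bond on the α face.

Step 17
Reactants: 27 9α,10α-epoxy-1αH,5βH,7αH-guai-3-en-8α-ol
Product: 28 9α,10α-epoxy-1αH,5βH,7αH-guai-3-en-8-one
Conditions: Dess–Martin periodinane, pyridine, CH2Cl2, 0 °C → rt
Reagents that add atoms: none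
Why: Dess–Martin oxidation of the secondary alcohol under buffered conditions gives the α,β-epoxy ketone without opening the oxirane or epimerising C7.

Step 18
Reactants: 28 9α,10α-epoxy-1αH,5βH,7αH-guai-3-en-8-one
Product: 29 10α-hydroxy-1αH,5βH,7αH-guai-3-en-8-one
Conditions: SmI2 (2.5 equiv), THF/MeOH, −90 °C
Reagents that add atoms: none
Why: SmI2 reductive cleavage of the Cα–O bond of the α,β-epoxy ketone (ketyl formation then β-elimination) gives the β-hydroxy ketone; the C10–O bond is not broken, so the 10α-hydroxyl/10β-methyl centre is kept.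

Step 19
Reactants: 29 10α-hydroxy-1αH,5βH,7αH-guai-3-en-8-one
Product: 30 1αH,5βH,7αH-guai-3-ene-8β,10α-diol
Conditions: Me4NBH(OAc)3, MeCN/AcOH (1:1), −30 → −20 °C
Reagents that add atoms: none
Why: Evans–Saksena hydroxyl-directed reduction: the borohydride bound to the 10α-oxygen delivers hydride intramolecularly to the α face of the C8 ketone, which is also the face anti to the 7β-isopropyl group, giving the 8β-alcohol (trans-1,3-diol).

Step 20
Reactants: 30 1αH,5βH,7αH-guai-3-ene-8β,10α-diol; 22 3-[(tert-butyldimethylsilyl)oxy]-4-methoxybenzoyl chloride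
Product: 31 8β-{3-[(tert-butyldimethylsilyl)oxy]-4-methoxybenzoyloxy}-1αH,5βH,7αH-guai-3-en-10α-ol
Conditions: 22 (1.5 equiv), Et3N, DMAP (cat.), CH2Cl2, 0 → 40 °C
Reagents that add atoms: none
Why: DMAP-catalysed acylation esterifies the secondary C8 hydroxyl with retention, while the tertiary C10 hydroxyl is too hindered to react.

Step 21
Reactants: 31 8β-{3-[(tert-butyldimethylsilyl)oxy]-4-methoxybenzoyloxy}-1αH,5βH,7αH-guai-3-en-10α-ol
Product: 32 8β-{3-[(tert-butyldimethylsilyl)oxy]-4-methoxybenzoyloxy}-3α,4α-epoxy-1αH,5βH,7αH-guaian-10α-ol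
Conditions: dimethyldioxirane (acetone solution), CH2Cl2, −20 → 0 °C
Reagents that add atoms: dimethyldioxirane, CC1(C)OO1
Why: Neutral dioxirane epoxidation of the only remaining alkene is expected from the α face of the rigid trans-fused bicycle, anti to the pseudo-axial allylic C5–H and away from the axial 10β-methyl, which sets C3 and C4.

Step 22
Reactants: 32 8β-{3-[(tert-butyldimethylsilyl)oxy]-4-methoxybenzoyloxy}-3α,4α-epoxy-1αH,5βH,7αH-guaian-10α-ol
Product: 33 3α,4α-epoxy-8β-(3-hydroxy-4-methoxybenzoyloxy)-1αH,5βH,7αH-guaian-10α-ol (CNP0264062.2)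
Conditions: Bu4NF, AcOH (1:1), THF, 0 °C
Reagents that add atoms: none
Why: Fluoride-mediated desilylation frees the phenol, and the acetic acid buffer keeps the oxirane, the ester and the tertiary alcohol intact.

## Compound list

1 | (R)-4-[(tert-butyldimethylsilyl)oxy]cyclopent-2-en-1-one | O=C1C=C[C@H](O[Si](C)(C)C(C)(C)C)C1 | starting material
2 | trimethylsilyl enol ether of 3 (3,4-trans) | C[Si](C)(C)OC1=C[C@@H](C(C)=C)[C@H](O[Si](C)(C)C(C)(C)C)C1 | intermediate
3 | (3S,4R)-4-[(tert-butyldimethylsilyl)oxy]-3-(prop-1-en-2-yl)cyclopentan-1-one | O=C1C[C@@H](C(C)=C)[C@H](O[Si](C)(C)C(C)(C)C)C1 | intermediate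
4 | (R)-4-(prop-1-en-2-yl)cyclopent-2-en-1-one | O=C1C[C@@H](C(C)=C)C=C1 | intermediate
5 | (R)-2-iodo-4-(prop-1-en-2-yl)cyclopent-2-en-1-one | O=C1C[C@@H](C(C)=C)C=C1I | intermediate
6 | (R)-2-methyl-4-(prop-1-en-2-yl)cyclopent-2-en-1-one | O=C1C[C@@H](C(C)=C)C=C1C | intermediate
7 | (1S,4R)-2-methyl-4-(prop-1-en-2-yl)cyclopent-2-en-1-ol (cis) | CC1=C[C@H](C(C)=C)C[C@@H]1O | intermediate
8 | (1S,4R)-2-methyl-4-(prop-1-en-2-yl)cyclopent-2-en-1-yl pyridine-2-carboxylate | CC1=C[C@H](C(C)=C)C[C@@H]1OC(=O)c1ccccn1 | intermediate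
9 | (R)-4-benzyloxazolidin-2-one | O=C1N[C@H](Cc2ccccc2)CO1 | starting material
10 | 3-methylbutanoyl chloride | CC(C)CC(Cl)=O | starting material
11 | (R)-4-benzyl-3-(3-methylbutanoyl)oxazolidin-2-one | CC(C)CC(=O)N1[C@H](Cc2ccccc2)COC1=O | intermediate
12 | acrolein (prop-2-enal) | C=CC=O | starting material
13 | dibutylboron (Z)-enolate of 11 | CC(C)/C=C(\OB(CCCC)CCCC)N1[C@H](Cc2ccccc2)COC1=O | intermediate
14 | dibutylboron aldolate of 15 | C=C[C@H](OB(CCCC)CCCC)[C@@H](C(C)C)C(=O)N1[C@H](Cc2ccccc2)COC1=O | intermediate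
15 | (R)-4-benzyl-3-[(2R,3S)-3-hydroxy-2-(propan-2-yl)pent-4-enoyl]oxazolidin-2-one | C=C[C@H](O)[C@@H](C(C)C)C(=O)N1[C@H](Cc2ccccc2)COC1=O | intermediate
16 | (R)-4-benzyl-3-{(2R,3S)-2-(propan-2-yl)-3-[(triethylsilyl)oxy]pent-4-enoyl}oxazolidin-2-one | C=C[C@H](O[Si](CC)(CC)CC)[C@@H](C(C)C)C(=O)N1[C@H](Cc2ccccc2)COC1=O | intermediate
17 | (2S,3S)-2-(propan-2-yl)-3-[(triethylsilyl)oxy]pent-4-en-1-ol | C=C[C@H](O[Si](CC)(CC)CC)[C@@H](C(C)C)CO | intermediate
18 | (3S,4R)-4-(bromomethyl)-5-methyl-3-[(triethylsilyl)oxy]hex-1-ene | C=C[C@H](O[Si](CC)(CC)CC)[C@@H](C(C)C)CBr | intermediate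
19 | isovanillin (3-hydroxy-4-methoxybenzaldehyde) | COc1ccc(C=O)cc1O | starting material
20 | 3-[(tert-butyldimethylsilyl)oxy]-4-methoxybenzaldehyde | COc1ccc(C=O)cc1O[Si](C)(C)C(C)(C)C | intermediate
21 | 3-[(tert-butyldimethylsilyl)oxy]-4-methoxybenzoic acid | COc1ccc(C(=O)O)cc1O[Si](C)(C)C(C)(C)C | intermediate
22 | 3-[(tert-butyldimethylsilyl)oxy]-4-methoxybenzoyl chloride | COc1ccc(C(Cl)=O)cc1O[Si](C)(C)C(C)(C)C | intermediate
23 | Grignard reagent of 18 | C=C[C@H](O[Si](CC)(CC)CC)[C@@H](C(C)C)C[Mg]Br | intermediate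
24 | triethylsilyl ether of 25 | C=C[C@H](O[Si](CC)(CC)CC)[C@@H](C(C)C)C[C@@H]1C(C)=CC[C@H]1C(C)=C | intermediate
25 | (3S,4R)-5-methyl-4-{[(1S,5R)-2-methyl-5-(prop-1-en-2-yl)cyclopent-2-en-1-yl]methyl}hex-1-en-3-ol | C=C[C@H](O)[C@@H](C(C)C)C[C@@H]1C(C)=CC[C@H]1C(C)=C | intermediate
26 | 1αH,5βH,7αH-guaia-3,9-dien-8α-ol | O[C@H]1C=C(C)[C@@H]2CC=C(C)[C@H]2C[C@@H]1C(C)C | intermediate
27 | 9α,10α-epoxy-1αH,5βH,7αH-guai-3-en-8α-ol | O[C@H]1[C@H]2O[C@@]2(C)[C@@H]3CC=C(C)[C@H]3C[C@@H]1C(C)C | intermediate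
28 | 9α,10α-epoxy-1αH,5βH,7αH-guai-3-en-8-one | O=C1[C@H]2O[C@@]2(C)[C@@H]3CC=C(C)[C@H]3C[C@@H]1C(C)C | intermediate
29 | 10α-hydroxy-1αH,5βH,7αH-guai-3-en-8-one | O=C1C[C@@](C)(O)[C@@H]2CC=C(C)[C@H]2C[C@@H]1C(C)C | intermediate
30 | 1αH,5βH,7αH-guai-3-ene-8β,10α-diol | O[C@@H]1C[C@@](C)(O)[C@@H]2CC=C(C)[C@H]2C[C@@H]1C(C)C | intermediate
31 | 8β-{3-[(tert-butyldimethylsilyl)oxy]-4-methoxybenzoyloxy}-1αH,5βH,7αH-guai-3-en-10α-ol | COc1ccc(C(=O)O[C@@H]2C[C@@](C)(O)[C@@H]3CC=C(C)[C@H]3C[C@@H]2C(C)C)cc1O[Si](C)(C)C(C)(C)C | intermediate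
32 | 8β-{3-[(tert-butyldimethylsilyl)oxy]-4-methoxybenzoyloxy}-3α,4α-epoxy-1αH,5βH,7αH-guaian-10α-ol | COc1ccc(C(=O)O[C@@H]2C[C@@](C)(O)[C@@H]3C[C@H]4O[C@@]4(C)[C@H]3C[C@@H]2C(C)C)cc1O[Si](C)(C)C(C)(C)C | intermediate
33 | 3α,4α-epoxy-8β-(3-hydroxy-4-methoxybenzoyloxy)-1αH,5βH,7αH-guaian-10α-ol (CNP0264062.2) | COc1ccc(C(=O)O[C@@H]2C[C@@](C)(O)[C@@H]3C[C@H]4O[C@@]4(C)[C@H]3C[C@@H]2C(C)C)cc1O | target

## Step count and risks

Total step count: 22.
Longest linear sequence: 14 steps (steps 1–5 or steps 6–10, then steps 14–22); fragment C adds 3 steps off the main line.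

Steps most likely to fail:

Step 14 (anti-SN2′ coupling). A β-branched alkylcopper may attack the α-carbon instead, or convert poorly. The fallback makes the C5–C6 bond by 1,4-addition. It sets out from enone 6 (steps 4 and 5 are then not needed) and Grignard reagent 23. Reagent 23 is turned into the magnesium cuprate with CuBr·SMe2 and added to 6 at −78 °C, anti to the isopropenyl group. The enolate is trapped with N-(5-chloropyridin-2-yl)triflimide as the C3 enol triflate F1. Pd(OAc)2/PPh3 with Bu3N and HCO2H in DMF at 60 °C then reduces the C–OTf bond. This comes back to the route at silyl ether 24, which is taken through the acid treatment of step 14 to 25.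

Step 15 (ring-closing metathesis). The free allylic alcohol may isomerise to the ethyl ketone, or the trisubstituted trans-fused cycloheptene may close slowly. The fallback sets out from silyl ether 24, isolated by leaving out the acid treatment of step 14. Metathesis on the protected substrate (second-generation Hoveyda–Grubbs catalyst, toluene, 80 °C) gives the ring-closed silyl ether F2. Tetrabutylammonium fluoride in THF then removes the silyl group, and the route is rejoined at 26.

Step 21 (facial selectivity of the last epoxidation). If the dioxirane attacks mainly the β face, the outcome is inverted through a halohydrin. The fallback sets out from 31. N-Bromosuccinimide in aqueous THF at 0 °C forms the bromonium ion on the β face, and water opens it at the tertiary C4 from the α face to give the 3β-bromo-4α-hydroxy compound, bromohydrin F3. K2CO3 in methanol then closes the oxirane by displacing bromide from the α face and also cleaves the aryl silyl ether. The fallback therefore comes back at target 33 and makes step 22 unnecessary.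

Further compounds

F1 | step 14 | C3 enol triflate: trans-2-methyl-4-(prop-1-en-2-yl)-3-{(2R,3S)-2-(propan-2-yl)-3-[(triethylsilyl)oxy]pent-4-en-1-yl}cyclopent-1-en-1-yl trifluoromethanesulfonate | C=C[C@H](O[Si](CC)(CC)CC)[C@@H](C(C)C)C[C@@H]1C(C)=C(OS(=O)(=O)C(F)(F)F)C[C@H]1C(C)=C
F2 | step 15 | ring-closed silyl ether: 8α-[(triethylsilyl)oxy]-1αH,5βH,7αH-guaia-3,9-diene | CC[Si](CC)(CC)O[C@H]1C=C(C)[C@@H]2CC=C(C)[C@H]2C[C@@H]1C(C)C
F3 | step 21 | bromohydrin: 3β-bromo-8β-{3-[(tert-butyldimethylsilyl)oxy]-4-methoxybenzoyloxy}-1αH,5βH,7αH-guaiane-4α,10α-diol | COc1ccc(C(=O)O[C@@H]2C[C@@](C)(O)[C@@H]3C[C@H](Br)[C@@](C)(O)[C@H]3C[C@@H]2C(C)C)cc1O[Si](C)(C)C(C)(C)C
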